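Follow the reagent down through its own falling concentration before reading any curve: these flasks differ in temperature, and the question is how the selectivity, the share of target in target plus side product, answers to that.

in all of them: substrate 20 mM; reagent 18.0 mM; time 5.0 h

| charge | temperature |
|---|---|
| Thursday's | 75 °C |
| Friday's | 90 °C |
| Monday's | 60 °C |
| Sunday's | 105 °C |

    substrate + reagent → target (k1 = 2.9 M⁻¹ min⁻¹, Ea1 = 61.0 kJ mol⁻¹)
    substrate + 2 reagent → side product (k2 = 100 M⁻² min⁻¹, Ea2 = 62.0 kJ mol⁻¹)
    2 reagent → self-condensation product (k3 = 3.2 M⁻¹ min⁻¹, Ea3 = 55.0 kJ mol⁻¹)
    substrate → decomposition product (k4 = 3.2 × 10⁻⁵ min⁻¹, Ea4 = 130 kJ mol⁻¹)
    (constants at 90 °C)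

- where a step has two of a species, its rate is k times that concentration squared, and two are used at each turn
- the constants hold at 90 °C; other temperatures follow from the activation energies

* the flask that comes out highest in share of target in all that became target or side product, or "all alike" when all lie within 1.5 percentage points (Thursday's / Friday's / Monday's / Sunday's / all alike)
* share of target in all that became target or side product, Thursday's
* share of target in all that became target or side product, Friday's
* share of target in all that became target or side product, Monday's
* share of target in all that became target or side product, Sunday's

I write k_target, k_side and k_self for the constants of the steps to target, to side product and of self-condensation, and I freeze the substrate. Assuming it loses an amount equal to half the reagent charge, I hold it at its mean, 15.5 mM. Reagent then leaves by the target step in proportion to k_target·c(substrate), and by the two steps that spend two of it in proportion to 2(k_side·c(substrate) + k_self)·c(reagent). These are equal at the crossover level c_L = k_target·c(substrate)/[2(k_side·c(substrate) + k_self)], which is 4.73 mM with Friday's constants: the reagent concentration at which the target step takes as much reagent as the other two together. Summing over the fall from the charge gives target = c_L·ln(1 + charged c(reagent)/c_L) = 7.43 mM. The rest of the reagent divides between the two-reagent steps and yields 1.73 mM of side product, so the share is 81.1 %.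

Now the settings. Temperature: from the coldest flask to the hottest, the target step speeds up by 13.7, the side step by 14 and self-condensation by 11. Cutting k_self by the whole ratio 0.773 and leaving the other two constants as they are gives c_L = 5.59 mM and a share of 80.8 %, a shift smaller than the margin.

Time: well below c_L the decay is pseudo-first-order, and by the target step on Friday's constants, with the substrate frozen, it halves in 15.4 min. Multiplied by the whole span that is 3.53 h, an overstatement for Monday's flask, and 0.706 of 5.0 h, so I expect Monday's to end with some reagent unspent and its share slightly low.

Charge: 18.0 mM stands above c_L, so on Friday's constants the two-reagent steps together take more reagent at the start than the target step.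

I commit to all alike, near 81.1 %. The forecast also says all alike, with 81 % for Thursday's, 80.7 % for Friday's, 81.4 % for Monday's and 80.4 % for Sunday's, on the ground that "the share is set by how the reagent divides among the three reagent-consuming steps". It puts Monday's highest where I put it low.

The computed verdict is all alike: 80.8 % for Thursday's, 80.6 % for Friday's, 80.1 % for Monday's and 80.3 % for Sunday's. The spread of 0.70 percentage points is under the margin, so the forecast's verdict held although its order did not.

Monday's flask has not come to rest at 5.0 h: its reagent stands at 0.564 mM, below the c_L reckoned on Friday's constants. After 50.0 h, ten times as long, Monday's target goes from 32.9 % to 35.5 %, its side product stays at 8.18 %, and its share reaches 81.3 %. In Sunday's flask the longer wait leaves the share where it was, while its substrate still falls from 49.7 % to 30.9 %.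

Take the neighbour of Thursday's charged with 4.5 mM of reagent, still on Friday's constants. Substrate freezes at 18.9 mM, so c_L = 5.38 mM, above the charge, and the reckoning gives 3.27 mM of target, 0.228 mM of side product and a share of 93.5 %. The computed flask gives 93.6 %, with target at 16.1 % and side product at 1.11 % of the substrate charged.

Its constants were chosen freely; the flask was simulated.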